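Count the coupling partner against the substrate before you reckon any rate.

| flask | substrate | coupling partner | remark | time |
|---|---|---|---|---|
| east | 0.94 M | 2.5 M | run made earlier |  |
| autumn | 0.94 M | 1.69 M |  | 20 h |
| noon | 0.94 M | 1.69 M |  | 60 h |
| midnight | 0.94 M | 1.69 M |  | 180 h |

east run (percent of the substrate charged)

| time / h | double product / % | substrate / % | tris adduct / % | mono adduct / % |
|---|---|---|---|---|
| 0.500 | 0 | 96 | 0 | 9 |
| 1.00 | 0 | 93 | 1 | 5 |
| 1.50 | 0 | 85 | 1 | 14 |
| 2.50 | 3 | 81 | 5 | 15 |
| 3.00 | 6 | 78 | 4 | 19 |
| 4.00 | 11 | 67 | 0 | 24 |

(scatter of a reading: 2 percentage points)

* which of these there is most of at the end, counted by the substrate in it, autumn (tris adduct / mono adduct / substrate / double product)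
* which of these there is most of at the end, counted by the substrate in it, noon (tris adduct / mono adduct / substrate / double product)
* which of these there is most of at the end, counted by the substrate in it, midnight (tris adduct / mono adduct / substrate / double product)
* the largest of these amounts at the end, in percent of the substrate charged, autumn
* the largest of these amounts at the end, in percent of the substrate charged, noon
* the largest of these amounts at the end, in percent of the substrate charged, midnight

- steps under discussion: substrate + coupling partner -> mono adduct + released group; coupling partner + mono adduct -> double product + released group; coupling partner + double product -> tris adduct + released group; coupling partner + tris adduct -> over-reaction product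

1. Each step takes one coupling partner. So take the partner budget, the partner charged per substrate charged: 1.80 equivalents in autumn, noon and midnight. Call the partner taken so far, per substrate charged, the spent amount.

2. Main step alone: the substrate goes to mono adduct and 0.800 equivalents stay over.

3. Add the mono step: each double product costs 2, so the budget allows double product up to 90.0%.

4. Add the rest. In the east run tris adduct reads 5% and 4% beside double product at 3% and 6%, then 0%, with a scatter of 2 percentage points. I therefore do not treat the tris step as a small correction, and I start with equal steps. Substrate is then e to the minus spent, mono adduct is that times spent, and double product is that times spent squared over 2.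

5. East substrate reads 67% at 4.00 h, a decay of 0.100 h⁻¹. Scaled to these charges, the partner falls at 0.0376 h⁻¹, and spent is the budget times one minus e to the minus that rate times time. That gives 0.951 in autumn, 1.61 at noon and 1.80 at midnight.

6. Autumn: substrate 38.6% leads mono adduct at 36.7%.

7. The east double product reads 11% where equal steps give 5.37%, so I take the mono step as faster. At 4.00 h the east ratio of double product to mono adduct reads 0.458 where equal steps give 0.200, a factor of 2.29. I keep the equal-step sum of mono adduct and double product and share it by the equal-step ratio times that factor. Double product then comes to 28.3% in autumn, less than substrate. At noon it comes to 37.7%, ahead of the others, and at midnight to 38.1%, again ahead.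

The forecast differs from my noon and midnight figures: it says substrate at 38%, double product at 62% and double product at 73%, with “Partner starvation and tris leakage bring this to about 73%”.

    substrate + coupling partner → mono adduct + released group (k = 7.00 × 10⁻⁴ L mol⁻¹ min⁻¹)
    coupling partner + mono adduct → double product + released group (k = 0.00130 L mol⁻¹ min⁻¹)
    coupling partner + double product → tris adduct + released group (k = 7.70 × 10⁻⁴ L mol⁻¹ min⁻¹)
    coupling partner + tris adduct → over-reaction product (k = 3.80 × 10⁻⁴ L mol⁻¹ min⁻¹)

The flasks give substrate at 39.4% in autumn, double product at 29.9% at noon and double product at 30.1% at midnight. At midnight the coupling partner, the limiting reagent, is down to 0.0593% of its charge with substrate still at 20.7%. Now take the neighbour of autumn charged with 2.3 M of substrate: its budget is 0.735 equivalents, and with 10% of its partner left at 20.0 h, spent is 0.659, which gives substrate 51.7%. That neighbour flask holds 56.3%.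

The readings were computed from invented constants; noise was put on by code.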